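## Retrosynthetic overview

1. Target ⇐ ester hydrolysis ⇐ Negishi methylation of an alkenyl triflate (C3–CH3) ⇐ kinetic enol triflate of ketone 14.
2. C5–isopropenyl ⇐ catalyst-controlled Rh/BINAP 1,4-addition of an isopropenyl boronate to enone 12, itself from ketone 10 by Saegusa oxidation.
3. Key disconnection: the CH2–O(coumarin) bond, made by a catalyst-controlled oxa-Michael addition/protonation of umbelliferone onto the exocyclic enone 8; this step also sets C2.
4. 8 ⇐ regiospecific Mannich methylenation of the enolate from a Cu-catalysed asymmetric conjugate addition of Me3Al (quaternary C1) to enone 3 ⇐ Negishi coupling of 3-bromocyclohex-2-enone with a zinc homoenolate.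
5. Rings: none is formed. The carbocycle is bought as 3-bromocyclohex-2-en-1-one and the coumarin as umbelliferone.

Assumption: the catalyst antipodes named in steps 2 and 6 are assigned by analogy with the closest precedents; if a first run shows the opposite sense, the mirror-image catalyst is used instead.

Ring locants in the "Why" lines are those of the target: C1 (quaternary), C2 (CH–CH2OAr), C3 (C–CH3), C4 (=CH), C5 (CH–isopropenyl), C6 (CH2).

## Route

Step 1
Reactants: 1 3-bromocyclohex-2-en-1-one; 2 (3-ethoxy-3-oxopropyl)zinc bromide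
Product: 3 ethyl 3-(3-oxocyclohex-1-en-1-yl)propanoate
Conditions: Pd(PPh3)4 (3 mol%), THF, 50 °C
Reagents that add atoms: none
Why: Negishi coupling; the β-bromo enone undergoes fast oxidative addition and the zinc homoenolate carries the ester unchanged; no stereocentre is formed.

Step 2
Reactants: 3 ethyl 3-(3-oxocyclohex-1-en-1-yl)propanoate
Product: 5 ethyl 3-[(1S)-1-methyl-3-(trimethylsilyloxy)cyclohex-2-en-1-yl]propanoate, via dimethylaluminium enolate 4 (not isolated)
Conditions: Me3Al (1.5 equiv), CuTC (2 mol%), (R,R)-SimplePhos-type phosphoramidite (4 mol%), Et2O, −30 °C; then TMSOTf, −30 → 0 °C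
Reagents that add atoms: trimethylaluminium (C[Al](C)C); trimethylsilyl trifluoromethanesulfonate (C[Si](C)(C)OS(=O)(=O)C(F)(F)F)
Why: Cu-catalysed asymmetric conjugate addition of Me3Al to a β-substituted cyclohexenone (Alexakis type) builds the quaternary C1 by ligand-controlled face selection, and O-silylation of the regiospecific aluminium enolate fixes the enol double bond towards C2 for step 3.

Step 3
Reactants: 5 ethyl 3-[(1S)-1-methyl-3-(trimethylsilyloxy)cyclohex-2-en-1-yl]propanoate
Product: 8 ethyl 3-[(1S)-1-methyl-2-methylidene-3-oxocyclohexyl]propanoate, via Mannich base 6 (not isolated), via ammonium iodide 7 (not isolated)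
Conditions: Me2N+=CH2 I− (1.3 equiv), CH2Cl2, rt; then MeI, MeOH, rt; then aq. NaHCO3, CH2Cl2, rt
Reagents that add atoms: N,N-dimethylmethyleneiminium iodide (C=[N+](C)C.[I-])
Why: Mukaiyama–Mannich reaction of the silyl enol ether with Eschenmoser's salt followed by Hofmann-type elimination puts the methylene on the hindered C2 only, because the enol ether regiochemistry was fixed in step 2; no stereocentre is formed.

Step 4
Reactants: 8 ethyl 3-[(1S)-1-methyl-2-methylidene-3-oxocyclohexyl]propanoate; 9 7-hydroxy-2H-chromen-2-one (umbelliferone)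
Product: 10 ethyl 3-[(1S,2S)-1-methyl-3-oxo-2-{[(2-oxo-2H-chromen-7-yl)oxy]methyl}cyclohexyl]propanoate
Conditions: 9 (1.1 equiv), quinine- or quinidine-derived 3,5-bis(trifluoromethyl)phenyl squaramide (10 mol%) of the pseudo-enantiomeric series that gives the (2S) product, CH2Cl2/toluene 1:1, −20 °C
Reagents that add atoms: none
Why: Proposed new method: catalyst-controlled oxa-Michael addition/protonation, in which the quinuclidine nitrogen deprotonates the acidic phenol 9 (pKa about 7.8), the squaramide hydrogen-bonds the ketone of 8, the phenoxide adds to the unhindered exocyclic CH2 and the catalyst-bound enol(ate) is protonated on one face by the quinuclidinium N–H to set C2 (2S in 10); the two ring faces differ only by CH3 versus CH2CH2CO2Et on C1, so the substrate has almost no bias and the catalyst decides, and the product should not epimerise at −20 °C because its α-C–H is far too weakly acidic for the amine; the closest known reaction type is the cinchona (thio)urea/squaramide-catalysed thia-Michael addition with enantioselective protonation of α-substituted acrylates and enones, and to my knowledge a phenol version that sets the α-stereocentre of a 2-methylenecycloalkanone has not been shown.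

Step 5
Reactants: 10 ethyl 3-[(1S,2S)-1-methyl-3-oxo-2-{[(2-oxo-2H-chromen-7-yl)oxy]methyl}cyclohexyl]propanoate
Product: 12 ethyl 3-[(1R,6S)-1-methyl-5-oxo-6-{[(2-oxo-2H-chromen-7-yl)oxy]methyl}cyclohex-3-en-1-yl]propanoate, via trimethylsilyl enol ether 11 (not isolated)
Conditions: LiHMDS, TMSCl, THF, −78 °C; then Pd(OAc)2 (1.05 equiv), MeCN, rt
Reagents that add atoms: none
Why: Kinetic deprotonation takes the C4 methylene and not the hindered C2 methine (so C2 is not epimerised and the aryloxide is not eliminated), and Saegusa–Ito oxidation of the silyl enol ether gives the C4=C5 enone, the only side on which unsaturation is possible.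

Step 6
Reactants: 12 ethyl 3-[(1R,6S)-1-methyl-5-oxo-6-{[(2-oxo-2H-chromen-7-yl)oxy]methyl}cyclohex-3-en-1-yl]propanoate; 13 4,4,5,5-tetramethyl-2-(prop-1-en-2-yl)-1,3,2-dioxaborolane
Product: 14 ethyl 3-[(1R,2S,5S)-1-methyl-3-oxo-2-{[(2-oxo-2H-chromen-7-yl)oxy]methyl}-5-(prop-1-en-2-yl)cyclohexyl]propanoate
Conditions: 13 (2 equiv), [Rh(OH)((S)-binap)]2 (3 mol% Rh), dioxane/H2O 10:1, 35 °C
Reagents that add atoms: none
Why: Hayashi–Miyaura Rh-catalysed asymmetric 1,4-addition; (S)-BINAP, the antipode that gives (S)-3-substituted cyclohexanones from cyclohex-2-enone, delivers the isopropenyl group to the C5 face cis to the aryloxymethyl group (5S), the intrinsic facial bias of 12 being small because C1 carries two groups of similar size, and the near-neutral medium leaves the base-sensitive C2 centre alone.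

Step 7
Reactants: 14 ethyl 3-[(1R,2S,5S)-1-methyl-3-oxo-2-{[(2-oxo-2H-chromen-7-yl)oxy]methyl}-5-(prop-1-en-2-yl)cyclohexyl]propanoate
Product: 16 ethyl 3-[(1R,2S,5S)-1-methyl-2-{[(2-oxo-2H-chromen-7-yl)oxy]methyl}-5-(prop-1-en-2-yl)-3-{[(trifluoromethyl)sulfonyl]oxy}cyclohex-3-en-1-yl]propanoate, via potassium enolate 15 (not isolated)
Conditions: KHMDS (1.05 equiv), THF, −78 °C; then PhNTf2, −78 → −30 °C
Reagents that add atoms: N-phenylbis(trifluoromethanesulfonimide) (O=S(=O)(N(c1ccccc1)S(=O)(=O)C(F)(F)F)C(F)(F)F)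
Why: Kinetic enolisation again takes the C4 methylene instead of the hindered C2 methine, and O-triflation of the enolate (McMurry–Scott) places the C3=C4 double bond and locks C2, which is no longer α to a carbonyl.

Step 8
Reactants: 16 ethyl 3-[(1R,2S,5S)-1-methyl-2-{[(2-oxo-2H-chromen-7-yl)oxy]methyl}-5-(prop-1-en-2-yl)-3-{[(trifluoromethyl)sulfonyl]oxy}cyclohex-3-en-1-yl]propanoate
Product: 17 ethyl 3-[(1R,2R,5S)-1,3-dimethyl-2-{[(2-oxo-2H-chromen-7-yl)oxy]methyl}-5-(prop-1-en-2-yl)cyclohex-3-en-1-yl]propanoate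
Conditions: MeZnCl (2 equiv), Pd(PPh3)4 (5 mol%), THF, 50 °C
Reagents that add atoms: methylzinc chloride (C[Zn]Cl)
Why: Negishi cross-coupling of the alkenyl triflate installs the C3 methyl with the double bond held in place, and the organozinc tolerates the ethyl ester and the coumarin lactone; the change of the C2 descriptor from S to R is only a CIP priority change.

Step 9
Reactants: 17 ethyl 3-[(1R,2R,5S)-1,3-dimethyl-2-{[(2-oxo-2H-chromen-7-yl)oxy]methyl}-5-(prop-1-en-2-yl)cyclohex-3-en-1-yl]propanoate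
Product: 19 3-[(1R,2R,5S)-1,3-dimethyl-2-{[(2-oxo-2H-chromen-7-yl)oxy]methyl}-5-(prop-1-en-2-yl)cyclohex-3-en-1-yl]propanoic acid, via ring-opened trilithium salt 18 (not isolated)
Conditions: LiOH (4 equiv), THF/MeOH/H2O, rt, dark; then 1 M HCl to pH 2
Reagents that add atoms: lithium hydroxide ([Li+].[OH-])
Why: Saponification of the ethyl ester; the coumarin lactone opens reversibly to the (Z)-coumarinate under hydroxide and closes again on acidification, and no stereocentre is α to a carbonyl any more.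

## Compound list

1 | 3-bromocyclohex-2-en-1-one | O=C1C=C(Br)CCC1 | starting material
2 | (3-ethoxy-3-oxopropyl)zinc bromide | CCOC(=O)CC[Zn]Br | starting material
3 | ethyl 3-(3-oxocyclohex-1-en-1-yl)propanoate | CCOC(=O)CCC1=CC(=O)CCC1 | intermediate
4 | dimethylaluminium enolate of ethyl 3-[(1S)-1-methyl-3-oxocyclohexyl]propanoate (C2=C3 enolate) | C1CC(O[Al](C)C)=C[C@](C)(CCC(=O)OCC)C1 | intermediate
5 | ethyl 3-[(1S)-1-methyl-3-(trimethylsilyloxy)cyclohex-2-en-1-yl]propanoate | C1CC(O[Si](C)(C)C)=C[C@](C)(CCC(=O)OCC)C1 | intermediate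
6 | ethyl 3-[(1S)-2-[(dimethylamino)methyl]-1-methyl-3-oxocyclohexyl]propanoate (both C2 epimers) | C1CC(=O)C(CN(C)C)[C@](C)(CCC(=O)OCC)C1 | intermediate
7 | {[(2S)-2-(3-ethoxy-3-oxopropyl)-2-methyl-6-oxocyclohexyl]methyl}trimethylammonium iodide (both epimers at the ring CH) | C1CC(=O)C(C[N+](C)(C)C)[C@](C)(CCC(=O)OCC)C1.[I-] | intermediate
8 | ethyl 3-[(1S)-1-methyl-2-methylidene-3-oxocyclohexyl]propanoate | C1CC(=O)C(=C)[C@](C)(CCC(=O)OCC)C1 | intermediate
9 | 7-hydroxy-2H-chromen-2-one (umbelliferone) | Oc1ccc2ccc(=O)oc2c1 | starting material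
10 | ethyl 3-[(1S,2S)-1-methyl-3-oxo-2-{[(2-oxo-2H-chromen-7-yl)oxy]methyl}cyclohexyl]propanoate | C1CC(=O)[C@H](COc2ccc3ccc(=O)oc3c2)[C@](C)(CCC(=O)OCC)C1 | intermediate
11 | ethyl 3-[(1S,2S)-1-methyl-2-{[(2-oxo-2H-chromen-7-yl)oxy]methyl}-3-(trimethylsilyloxy)cyclohex-3-en-1-yl]propanoate | C1C=C(O[Si](C)(C)C)[C@H](COc2ccc3ccc(=O)oc3c2)[C@](C)(CCC(=O)OCC)C1 | intermediate
12 | ethyl 3-[(1R,6S)-1-methyl-5-oxo-6-{[(2-oxo-2H-chromen-7-yl)oxy]methyl}cyclohex-3-en-1-yl]propanoate | C1=CC(=O)[C@H](COc2ccc3ccc(=O)oc3c2)[C@](C)(CCC(=O)OCC)C1 | intermediate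
13 | 4,4,5,5-tetramethyl-2-(prop-1-en-2-yl)-1,3,2-dioxaborolane | CC(=C)B1OC(C)(C)C(C)(C)O1 | starting material
14 | ethyl 3-[(1R,2S,5S)-1-methyl-3-oxo-2-{[(2-oxo-2H-chromen-7-yl)oxy]methyl}-5-(prop-1-en-2-yl)cyclohexyl]propanoate | C=C(C)[C@@H]1CC(=O)[C@H](COc2ccc3ccc(=O)oc3c2)[C@](C)(CCC(=O)OCC)C1 | intermediate
15 | potassium enolate of 14 (C3=C4 enolate) | C=C(C)[C@@H]1C=C([O-])[C@H](COc2ccc3ccc(=O)oc3c2)[C@](C)(CCC(=O)OCC)C1.[K+] | intermediate
16 | ethyl 3-[(1R,2S,5S)-1-methyl-2-{[(2-oxo-2H-chromen-7-yl)oxy]methyl}-5-(prop-1-en-2-yl)-3-{[(trifluoromethyl)sulfonyl]oxy}cyclohex-3-en-1-yl]propanoate | C=C(C)[C@@H]1C=C(OS(=O)(=O)C(F)(F)F)[C@H](COc2ccc3ccc(=O)oc3c2)[C@](C)(CCC(=O)OCC)C1 | intermediate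
17 | ethyl 3-[(1R,2R,5S)-1,3-dimethyl-2-{[(2-oxo-2H-chromen-7-yl)oxy]methyl}-5-(prop-1-en-2-yl)cyclohex-3-en-1-yl]propanoate | C=C(C)[C@@H]1C=C(C)[C@H](COc2ccc3ccc(=O)oc3c2)[C@](C)(CCC(=O)OCC)C1 | intermediate
18 | trilithium salt of the saponified, lactone-opened form of 17 ((Z)-coumarinate phenoxide and side-chain carboxylate) | C=C(C)[C@@H]1C=C(C)[C@H](COc2ccc(/C=C\C(=O)[O-])c([O-])c2)[C@](C)(CCC(=O)[O-])C1.[Li+].[Li+].[Li+] | intermediate
19 | 3-[(1R,2R,5S)-1,3-dimethyl-2-{[(2-oxo-2H-chromen-7-yl)oxy]methyl}-5-(prop-1-en-2-yl)cyclohex-3-en-1-yl]propanoic acid | C=C(C)[C@@H]1C=C(C)[C@H](COc2ccc3ccc(=O)oc3c2)[C@](C)(CCC(=O)O)C1 | target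

## Step count and risk

Total step count: 9. Longest linear sequence: 9 steps (1 → 19); 2, 9 and 13 are bought and enter directly.

The three steps most likely to fail:

Step 4 (the proposed new reaction). The face selectivity of the protonation is untested, umbelliferone could react at carbon instead of oxygen, and the adduct could revert. The fallback uses known chemistry, sets out from 5 and comes back at 10. Lewis-acid-catalysed hydroxymethylation of silyl enol ether 5 with aqueous formaldehyde (Yb(OTf)3, THF/H2O, rt) gives the β-hydroxy ketone as a mixture of C2 epimers. Chromatography gives ethyl 3-[(1S,2S)-2-(hydroxymethyl)-1-methyl-3-oxocyclohexyl]propanoate F1. Mitsunobu etherification of F1 with 9 (PPh3, DIAD, THF, 0 °C → rt) then forms the same C–O bond and gives 10. The price is an unselective C2 and a separation.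

Step 5. The strong base could trigger loss of the β-aryloxide, and the Saegusa step uses stoichiometric palladium on a sensitive ketone. The fallback moves the desaturation ahead of the ether; it sets out from 3 and comes back at 12. Step 2 run with an aqueous quench gives ethyl 3-[(1S)-1-methyl-3-oxocyclohexyl]propanoate F2. Aerobic dehydrogenation (Pd(DMSO)2(TFA)2, O2, AcOH, 80 °C) can only desaturate away from the quaternary carbon and gives ethyl 3-[(1R)-1-methyl-5-oxocyclohex-3-en-1-yl]propanoate F3. α'-Methylenation at the only enolisable position (paraformaldehyde, N-methylanilinium trifluoroacetate, THF, reflux) gives ethyl 3-[(1R)-1-methyl-6-methylidene-5-oxocyclohex-3-en-1-yl]propanoate F4. Addition of 9 to the exocyclic methylene of F4 under the step 4 conditions gives 12 directly, so this fallback still depends on step 4 working.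

Step 6. The catalyst has to override whatever bias the C2 centre exerts, the coumarin is a second (slower) acceptor, and C2 is epimerisable in 12 and 14. The fallback replaces catalyst control by 1,3-chirality transfer; it sets out from 12 and comes back at 17, so steps 7 and 8 are skipped. MeMgBr/CeCl3 (THF, −78 °C) should add to the ketone anti to the C2 substituent and give ethyl 3-[(1R,5S,6S)-5-hydroxy-1,5-dimethyl-6-{[(2-oxo-2H-chromen-7-yl)oxy]methyl}cyclohex-3-en-1-yl]propanoate F5. Phenyl isocyanate converts it into ethyl 3-[(1R,5S,6S)-1,5-dimethyl-6-{[(2-oxo-2H-chromen-7-yl)oxy]methyl}-5-[(phenylcarbamoyl)oxy]cyclohex-3-en-1-yl]propanoate F6. Deprotonation of the carbamate and treatment with CuI and isopropenyllithium (carbamate-directed syn-SN2' substitution) delivers the isopropenyl group to C5 on the face of the leaving group and gives 17.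

Further compounds
F1 | step 4 | ethyl 3-[(1S,2S)-2-(hydroxymethyl)-1-methyl-3-oxocyclohexyl]propanoate | C1CC(=O)[C@H](CO)[C@](C)(CCC(=O)OCC)C1
F2 | step 5 | ethyl 3-[(1S)-1-methyl-3-oxocyclohexyl]propanoate | C1CC(=O)C[C@](C)(CCC(=O)OCC)C1
F3 | step 5 | ethyl 3-[(1R)-1-methyl-5-oxocyclohex-3-en-1-yl]propanoate | C1=CC(=O)C[C@](C)(CCC(=O)OCC)C1
F4 | step 5 | ethyl 3-[(1R)-1-methyl-6-methylidene-5-oxocyclohex-3-en-1-yl]propanoate | C1=CC(=O)C(=C)[C@](C)(CCC(=O)OCC)C1
F5 | step 6 | ethyl 3-[(1R,5S,6S)-5-hydroxy-1,5-dimethyl-6-{[(2-oxo-2H-chromen-7-yl)oxy]methyl}cyclohex-3-en-1-yl]propanoate | C1=C[C@](C)(O)[C@H](COc2ccc3ccc(=O)oc3c2)[C@](C)(CCC(=O)OCC)C1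
F6 | step 6 | ethyl 3-[(1R,5S,6S)-1,5-dimethyl-6-{[(2-oxo-2H-chromen-7-yl)oxy]methyl}-5-[(phenylcarbamoyl)oxy]cyclohex-3-en-1-yl]propanoate | C1=C[C@](C)(OC(=O)Nc2ccccc2)[C@H](COc2ccc3ccc(=O)oc3c2)[C@](C)(CCC(=O)OCC)C1
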